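The acetoxymethyl carbon on the carbinol carbon and C2 of the heptadienyl chain on the ring CH stand cis and 1,3 across the ring CH2 of the cyclopentane. Joined as a C=C bridge, they make that ring part of a bicyclo[2.2.1]heptene with the tertiary oxygen at a bridgehead. The key step is an auxiliary-controlled endo Diels–Alder reaction of 3-methyl-1-(triethylsilyloxy)cyclopenta-1,3-diene with an acrylimide. It forms both ring bonds that flank the dienophile carbons and sets the three ring stereocentres in one operation. Ozonolysis then cuts the bridge into aldehyde and methyl ketone. Ireland–Claisen rearrangement and metathesis build the cis-cyclopentenone, and a late Stille coupling brings in the peroxide.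

Key step: step 3

Remark: the methyl group and the cyclopentyl substituent on the cyclopentenone are read as cis, as the SMILES encodes; this α′ centre can epimerise, so it is set by acyclic stereocontrol and only neutral or weakly acidic steps follow ring closure.

Step 1
Reactants: 1 (S)-4-benzyl-1,3-oxazolidin-2-one; 2 acrylic acid
Product: 4 (S)-3-acryloyl-4-benzyl-1,3-oxazolidin-2-one, via acrylic pivalic anhydride 3 (not isolated)
Conditions: t-BuCOCl, Et3N, THF, −20 °C; then 1, LiCl, −20 °C → rt
Reagents that add atoms: none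
Why: Mixed-anhydride N-acylation of the oxazolidinone under LiCl/Et3N activation should give the acrylimide without touching the stereocentre of 1.

Step 2
Reactants: 5 3-methylcyclopent-2-en-1-one
Product: 7 3-methyl-1-(triethylsilyloxy)cyclopenta-1,3-diene, via cross-conjugated dienol ether 6 (not isolated)
Conditions: Et3SiOTf, Et3N, Et2O, 0 °C; pentane extraction; then PhMe (0.05 M), 70 °C, followed by 1H NMR; used at once
Reagents that add atoms: triethylsilyl trifluoromethanesulfonate CC[Si](CC)(CC)OS(=O)(=O)C(F)(F)F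
Why: Soft enolisation should first give the kinetic 2-silyloxydiene 6, and one thermal suprafacial [1,5]-hydrogen shift (sigmatropic rearrangement of cyclopentadienes) then relays it to the through-conjugated 1-silyloxy isomer 7, any further shift being slow because it must pass a non-conjugated 5-silyloxy isomer.

Step 3
Reactants: 7 3-methyl-1-(triethylsilyloxy)cyclopenta-1,3-diene; 4 (S)-3-acryloyl-4-benzyl-1,3-oxazolidin-2-one
Product: 8 (4S)-4-benzyl-3-{[(1S,2R,4S)-5-methyl-1-(triethylsilyloxy)bicyclo[2.2.1]hept-5-en-2-yl]carbonyl}-1,3-oxazolidin-2-one (endo adduct)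
Conditions: Et2AlCl (1.4 equiv), CH2Cl2, −78 °C; aq. NaHCO3/Rochelle salt
Reagents that add atoms: none
Why: Et2AlCl binds the imide as a cationic bidentate chelate (s-cis enoyl) and the electron-rich 1-silyloxydiene adds in a concerted, asynchronous, normal-demand [4πs+2πs] cycloaddition, the closest known type being the oxazolidinone-auxiliary-controlled Diels–Alder reaction of cyclopentadiene. The single ring-forming event is suprafacial on both partners and closes the cyclohexene of a bicyclo[2.2.1]heptene, whose one-carbon-bridged five-membered ring C(OSi)–CH2–CH–CH2–CH(acyl) is the cyclopentane of the target, so the ring arises by cycloaddition and not by a Baldwin-type closure. The acyl-bearing centre is set by the auxiliary (the benzyl group shields one face of the chelated acrylate), the endo rule places the acyl group cis to the C=C bridge, and the two bridgeheads are cis by geometric necessity, which gives the all-cis carbon substituents and the trans oxygen of the target. The regiochemistry ("ortho" to the silyloxy terminus, "para" to the 3-methyl group) is secured because both donors raise the HOMO coefficient at the unsubstituted diene terminus, which bonds to the β-CH2 of the acrylate. A stepwise Mukaiyama–Michael/ring-closure course would give the same adduct; the risk is arrest at the Michael stage, which the low temperature and the locked s-cis diene should suppress.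

Step 4
Reactants: 8 endo imide adduct
Product: 11 (3aR,5S,6aR)-5-acetyl-3a-(triethylsilyloxy)hexahydro-1H-cyclopenta[c]furan-1-one, via keto aldehyde 9 (not isolated), via hydroxy imide 10 (not isolated)
Conditions: O3, CH2Cl2, −78 °C; Me2S, −78 °C → rt; then NaBH(OAc)3, AcOH, 0 °C → rt; PPTS (cat.), rt
Reagents that add atoms: ozone [O-][O+]=O
Why: Ozonolysis cleaves the only alkene to aldehyde and methyl ketone, NaBH(OAc)3 reduces only the aldehyde, and the new primary hydroxyl, held cis to the imide, lactonises (5-exo-trig acyl transfer) with release of the auxiliary, the three ring stereocentres staying untouched.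

Step 5
Reactants: 11 lactone methyl ketone
Product: 12 (3aR,5S,6aR)-5-(1,1-dibromoprop-1-en-2-yl)-3a-(triethylsilyloxy)hexahydro-1H-cyclopenta[c]furan-1-one
Conditions: CBr4, PPh3, PhMe, 80 °C
Reagents that add atoms: carbon tetrabromide BrC(Br)(Br)Br
Why: Dibromomethylenation with Ph3P=CBr2 made in the flask (Ramirez/Corey–Fuchs olefination) should take place at the ketone only, the lactone carbonyl being inert to the ylide and the neutral medium sparing the epimerisable carbon next to the ketone.

Step 6
Reactants: 12 dibromoalkene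
Product: 13 (3aR,5S,6aR)-5-[(Z)-1-bromoprop-1-en-2-yl]-3a-(triethylsilyloxy)hexahydro-1H-cyclopenta[c]furan-1-one
Conditions: Bu3SnH (1.1 equiv), Pd(PPh3)4 (4 mol %), PhH, rt
Reagents that add atoms: none
Why: In this stereoselective palladium-catalysed hydrogenolysis of a 1,1-dibromoalkene, zerovalent palladium inserts into the less hindered C–Br bond (trans to the ring carbon) and the tin hydride replaces it by hydrogen, so the remaining bromine should stand cis to the ring (Z).

Step 7
Reactants: 13 (Z)-bromoalkenyl lactone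
Product: 16 (1R,2R,4S)-4-[(Z)-1-bromoprop-1-en-2-yl]-2-{[(tert-butyldimethylsilyl)oxy]methyl}-2-(triethylsilyloxy)cyclopentane-1-carboxylic acid, via lithium hydroxy carboxylate 14 (not isolated), via bis-silyl derivative 15 (not isolated)
Conditions: LiOH, THF/H2O, rt; evaporation; t-BuMe2SiCl, imidazole, DMF, rt; then K2CO3, MeOH/H2O; citric acid to pH 5
Reagents that add atoms: lithium hydroxide [Li+].[OH-]; tert-butyldimethylsilyl chloride CC(C)(C)[Si](C)(C)Cl
Why: Saponification opens the γ-lactone, exhaustive silylation of the salt caps both oxygens before relactonisation can occur, and mild carbonate methanolysis should cleave only the labile silyl ester.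

Step 8
Reactants: 16 silyl-protected acid
Product: 18 diazoketone 2-diazo-1-[(1R,2R,4S)-4-[(Z)-1-bromoprop-1-en-2-yl]-2-{[(tert-butyldimethylsilyl)oxy]methyl}-2-(triethylsilyloxy)cyclopentyl]ethan-1-one, via mixed anhydride 17 (not isolated)
Conditions: i-BuOCOCl, Et3N, THF, −15 °C; then CH2N2, Et2O, 0 °C → rt
Reagents that add atoms: diazomethane C=[N+]=[N-]
Why: This is the first stage of an Arndt–Eistert homologation, in which the mixed anhydride acylates diazomethane under conditions that should not epimerise the ring carbon.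

Step 9
Reactants: 19 (E)-pent-3-en-2-ol (racemic)
Product: 20 (S,E)-pent-3-en-2-ol
Conditions: immobilised Candida antarctica lipase B, vinyl acetate, hexane, rt, stopped a little beyond half conversion
Reagents that add atoms: none
Why: In this lipase-catalysed kinetic resolution by transesterification the enzyme should acetylate the (R)-alcohol and leave the (S)-alcohol.

Step 10
Reactants: 18 diazoketone; 20 (S,E)-pent-3-en-2-ol
Product: 22 (S,E)-pent-3-en-2-yl 2-[(1S,2R,4S)-4-[(Z)-1-bromoprop-1-en-2-yl]-2-{[(tert-butyldimethylsilyl)oxy]methyl}-2-(triethylsilyloxy)cyclopentyl]acetate, via ketene 21 (not isolated)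
Conditions: AgO2CPh (10 mol %), Et3N, THF, 20 (3 equiv), rt → 45 °C, dark
Reagents that add atoms: none
Why: Silver-catalysed Wolff rearrangement (the ring carbon migrates with retention) and capture of ketene 21 by the allylic alcohol complete the Arndt–Eistert homologation and install the Claisen partner in the same operation.

Step 11
Reactants: 22 allylic ester
Product: 25 (2S,3R,4E)-2-[(1S,2R,4S)-4-[(Z)-1-bromoprop-1-en-2-yl]-2-{[(tert-butyldimethylsilyl)oxy]methyl}-2-(triethylsilyloxy)cyclopentyl]-3-methylhex-4-enoic acid, via silyl ketene acetal 23 (not isolated), via trimethylsilyl ester 24 (not isolated)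
Conditions: LiN(i-Pr)2, THF, −78 °C; Me3SiCl; −78 °C → rt, then 50 °C; 1 M NaOH, then citric acid
Reagents that add atoms: none
Why: In this Ireland–Claisen rearrangement, kinetic enolisation in THF gives the (E)-O-silyl ketene acetal (ring cis to the allyloxy oxygen), and a chair transition state with the carbinol methyl equatorial should transfer the (S) carbinol centre to the (3R) methyl-bearing carbon and set the (2S) carbon anti to it, which is the cis relationship of the later cyclopentenone.

Step 12
Reactants: 25 Claisen acid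
Product: 27 (4S,4aS,6S,7aR)-6-[(Z)-1-bromoprop-1-en-2-yl]-7a-hydroxy-4-[(2R,3E)-pent-3-en-2-yl]hexahydrocyclopenta[c]pyran-3(1H)-one, via dihydroxy acid 26 (not isolated)
Conditions: HF·pyridine, THF, 0 °C → rt; then CSA (cat.), PhMe, rt
Reagents that add atoms: none
Why: Fluoride cleaves both silyl ethers and the δ-hydroxy acid, whose hydroxymethyl group and carboxyl-bearing arm are cis, should close to the six-membered lactone under mild acid, which activates the carboxyl carbon and masks the primary alcohol at once.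

Step 13
Reactants: 27 δ-lactone
Product: 28 (4S,5R,6E)-4-[(1S,2R,4S)-4-[(Z)-1-bromoprop-1-en-2-yl]-2-hydroxy-2-(hydroxymethyl)cyclopentyl]-5-methylocta-1,6-dien-3-one (in equilibrium with its six-membered lactol)
Conditions: CH2=CHMgBr (2.5 equiv), THF, −78 → −20 °C; aq. NH4Cl
Reagents that add atoms: vinylmagnesium bromide C=C[Mg]Br
Why: Addition of one vinyl nucleophile to the lactone should stop at the magnesium lactolate, which is stable at low temperature, so that work-up releases the vinyl ketone and the free primary alcohol, the first equivalent being consumed by the tertiary hydroxyl.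

Step 14
Reactants: 28 hydroxy dienone
Product: 29 (4R,5S)-5-[(1S,2R,4S)-4-[(Z)-1-bromoprop-1-en-2-yl]-2-hydroxy-2-(hydroxymethyl)cyclopentyl]-4-methylcyclopent-2-en-1-one
Conditions: second-generation Grubbs catalyst RuCl2(=CHPh)(PCy3)(H2IMes) (5 mol %), CH2Cl2, 40 °C
Reagents that add atoms: none
Why: Ring-closing metathesis of the vinyl ketone with the propenyl group closes the cyclopentenone with loss of propene under neutral conditions that should not epimerise the α′ centre, the trisubstituted vinyl bromide being inert.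

Step 15
Reactants: 29 cyclopentenone diol
Product: 30 {(1R,2S,4S)-4-[(Z)-1-bromoprop-1-en-2-yl]-1-hydroxy-2-[(1S,5R)-5-methyl-2-oxocyclopent-3-en-1-yl]cyclopentyl}methyl acetate
Conditions: Ac2O, pyridine, CH2Cl2, 0 °C
Reagents that add atoms: acetic anhydride CC(=O)OC(C)=O
Why: Acylation with acetic anhydride and pyridine should take the primary hydroxyl only, the tertiary one being far less reactive.

Step 16
Reactants: 31 2-methylbut-3-yn-2-ol
Product: 32 2-hydroperoxy-2-methylbut-3-yne
Conditions: 50 % aq. H2O2, H2SO4 (cat.), 0 °C → rt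
Reagents that add atoms: hydrogen peroxide OO
Why: Acid-catalysed perhydrolysis (SN1 substitution at the tertiary propargylic carbon by H2O2) should give the tertiary hydroperoxide.

Step 17
Reactants: 32 2-hydroperoxy-2-methylbut-3-yne
Product: 33 2-methoxy-2-[(2-methylbut-3-yn-2-yl)peroxy]propane
Conditions: 2-methoxypropene, PPTS (cat.), CH2Cl2, 0 °C
Reagents that add atoms: 2-methoxypropene C=C(C)OC
Why: Acid-catalysed addition of the hydroperoxide to the enol ether protects it as a peroxyketal that tolerates base and palladium.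

Step 18
Reactants: 33 peroxyketal alkyne
Product: 34 tributyl{(E)-3-[(2-methoxypropan-2-yl)peroxy]-3-methylbut-1-en-1-yl}stannane
Conditions: Bu3SnH, PdCl2(PPh3)2 (2 mol %), THF, 0 °C
Reagents that add atoms: tributyltin hydride CCCC[SnH](CCCC)CCCC
Why: Palladium-catalysed syn-hydrostannation of the terminal alkyne places tin at the unhindered terminus and should give the (E)-vinylstannane faster than the tin hydride can attack the peroxide.

Step 19
Reactants: 30 (Z)-vinyl bromide acetate; 34 (E)-vinylstannane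
Product: 35 {(1R,2S,4S)-1-hydroxy-4-[(2Z,4E)-6-[(2-methoxypropan-2-yl)peroxy]-6-methylhepta-2,4-dien-2-yl]-2-[(1S,5R)-5-methyl-2-oxocyclopent-3-en-1-yl]cyclopentyl}methyl acetate
Conditions: Pd2(dba)3 (5 mol %), AsPh3 (20 mol %), CuI (10 mol %), NMP, 45 °C, dark
Reagents that add atoms: none
Why: Stille cross-coupling with retention of both alkene geometries should join the (Z)-bromide and the (E)-stannane to the (2Z,4E)-diene under neutral conditions tolerated by the enone, the acetate and the peroxyketal.

Step 20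
Reactants: 35 peroxyketal
Product: 36 [(1R,2S,4S)-1-hydroxy-4-[(2Z,4E)-6-hydroperoxy-6-methylhepta-2,4-dien-2-yl]-2-[(1S,5R)-5-methyl-2-oxocyclopent-3-en-1-yl]cyclopentyl]methyl acetate
Conditions: PPTS (cat.), MeOH, 0 °C
Reagents that add atoms: none
Why: Acid-catalysed methanolysis of the peroxyketal (transketalisation to 2,2-dimethoxypropane) should free the hydroperoxide without touching the acetate or epimerising the cyclopentenone.

Compound list
1 | (S)-4-benzyl-1,3-oxazolidin-2-one | O=C1OC[C@H](Cc2ccccc2)N1 | starting material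
2 | acrylic acid | C=CC(=O)O | starting material
3 | acrylic pivalic anhydride | C=CC(=O)OC(=O)C(C)(C)C | intermediate
4 | (S)-3-acryloyl-4-benzyl-1,3-oxazolidin-2-one | C=CC(=O)N1[C@@H](Cc2ccccc2)COC1=O | intermediate
5 | 3-methylcyclopent-2-en-1-one | CC1=CC(=O)CC1 | starting material
6 | 1-methyl-3-(triethylsilyloxy)cyclopenta-1,3-diene (cross-conjugated dienol ether) | CC1=CC(O[Si](CC)(CC)CC)=CC1 | intermediate
7 | 3-methyl-1-(triethylsilyloxy)cyclopenta-1,3-diene | CC1=CCC(O[Si](CC)(CC)CC)=C1 | intermediate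
8 | (4S)-4-benzyl-3-{[(1S,2R,4S)-5-methyl-1-(triethylsilyloxy)bicyclo[2.2.1]hept-5-en-2-yl]carbonyl}-1,3-oxazolidin-2-one (endo) | C2[C@@]1(O[Si](CC)(CC)CC)C[C@@H](C(C)=2)C[C@H]1C(=O)N3[C@@H](Cc4ccccc4)COC3=O | intermediate
9 | (4S)-3-{[(1R,2R,4S)-4-acetyl-2-formyl-2-(triethylsilyloxy)cyclopentyl]carbonyl}-4-benzyl-1,3-oxazolidin-2-one (keto aldehyde) | O=C[C@@]1(O[Si](CC)(CC)CC)C[C@@H](C(C)=O)C[C@H]1C(=O)N3[C@@H](Cc4ccccc4)COC3=O | intermediate
10 | (4S)-3-{[(1R,2R,4S)-4-acetyl-2-(hydroxymethyl)-2-(triethylsilyloxy)cyclopentyl]carbonyl}-4-benzyl-1,3-oxazolidin-2-one (hydroxy imide) | OC[C@@]1(O[Si](CC)(CC)CC)C[C@@H](C(C)=O)C[C@H]1C(=O)N3[C@@H](Cc4ccccc4)COC3=O | intermediate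
11 | (3aR,5S,6aR)-5-acetyl-3a-(triethylsilyloxy)hexahydro-1H-cyclopenta[c]furan-1-one (cis-fused, acetyl on the lactone face) | O2C[C@@]1(O[Si](CC)(CC)CC)C[C@@H](C(C)=O)C[C@H]1C2=O | intermediate
12 | (3aR,5S,6aR)-5-(1,1-dibromoprop-1-en-2-yl)-3a-(triethylsilyloxy)hexahydro-1H-cyclopenta[c]furan-1-one | O2C[C@@]1(O[Si](CC)(CC)CC)C[C@@H](C(C)=C(Br)Br)C[C@H]1C2=O | intermediate
13 | (3aR,5S,6aR)-5-[(Z)-1-bromoprop-1-en-2-yl]-3a-(triethylsilyloxy)hexahydro-1H-cyclopenta[c]furan-1-one | O2C[C@@]1(O[Si](CC)(CC)CC)C[C@@H](/C(C)=C\Br)C[C@H]1C2=O | intermediate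
14 | lithium (1R,2R,4S)-4-[(Z)-1-bromoprop-1-en-2-yl]-2-(hydroxymethyl)-2-(triethylsilyloxy)cyclopentane-1-carboxylate | [Li+].OC[C@@]1(O[Si](CC)(CC)CC)C[C@@H](/C(C)=C\Br)C[C@H]1C(=O)[O-] | intermediate
15 | tert-butyldimethylsilyl ester of 16 (bis-silyl derivative) | CC(C)(C)[Si](C)(C)OC[C@@]1(O[Si](CC)(CC)CC)C[C@@H](/C(C)=C\Br)C[C@H]1C(=O)O[Si](C)(C)C(C)(C)C | intermediate
16 | (1R,2R,4S)-4-[(Z)-1-bromoprop-1-en-2-yl]-2-{[(tert-butyldimethylsilyl)oxy]methyl}-2-(triethylsilyloxy)cyclopentane-1-carboxylic acid | CC(C)(C)[Si](C)(C)OC[C@@]1(O[Si](CC)(CC)CC)C[C@@H](/C(C)=C\Br)C[C@H]1C(=O)O | intermediate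
17 | isobutyl carbonic mixed anhydride of 16 | CC(C)(C)[Si](C)(C)OC[C@@]1(O[Si](CC)(CC)CC)C[C@@H](/C(C)=C\Br)C[C@H]1C(=O)OC(=O)OCC(C)C | intermediate
18 | 2-diazo-1-[(1R,2R,4S)-4-[(Z)-1-bromoprop-1-en-2-yl]-2-{[(tert-butyldimethylsilyl)oxy]methyl}-2-(triethylsilyloxy)cyclopentyl]ethan-1-one | CC(C)(C)[Si](C)(C)OC[C@@]1(O[Si](CC)(CC)CC)C[C@@H](/C(C)=C\Br)C[C@H]1C(=O)C=[N+]=[N-] | intermediate
19 | (E)-pent-3-en-2-ol (racemic) | C/C=C/C(C)O | starting material
20 | (S,E)-pent-3-en-2-ol | C/C=C/[C@H](C)O | intermediate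
21 | 2-[(1S,2R,4S)-4-[(Z)-1-bromoprop-1-en-2-yl]-2-{[(tert-butyldimethylsilyl)oxy]methyl}-2-(triethylsilyloxy)cyclopentyl]ethen-1-one (ketene) | CC(C)(C)[Si](C)(C)OC[C@@]1(O[Si](CC)(CC)CC)C[C@@H](/C(C)=C\Br)C[C@H]1C=C=O | intermediate
22 | (S,E)-pent-3-en-2-yl 2-[(1S,2R,4S)-4-[(Z)-1-bromoprop-1-en-2-yl]-2-{[(tert-butyldimethylsilyl)oxy]methyl}-2-(triethylsilyloxy)cyclopentyl]acetate | CC(C)(C)[Si](C)(C)OC[C@@]1(O[Si](CC)(CC)CC)C[C@@H](/C(C)=C\Br)C[C@H]1CC(=O)O[C@@H](C)/C=C/C | intermediate
23 | (E)-O-trimethylsilyl ketene acetal of 22 (cyclopentyl group trans to OSiMe3) | CC(C)(C)[Si](C)(C)OC[C@@]1(O[Si](CC)(CC)CC)C[C@@H](/C(C)=C\Br)C[C@H]1/C=C(/O[Si](C)(C)C)O[C@@H](C)/C=C/C | intermediate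
24 | trimethylsilyl ester of 25 | CC(C)(C)[Si](C)(C)OC[C@@]1(O[Si](CC)(CC)CC)C[C@@H](/C(C)=C\Br)C[C@H]1[C@H]([C@H](C)/C=C/C)C(=O)O[Si](C)(C)C | intermediate
25 | (2S,3R,4E)-2-[(1S,2R,4S)-4-[(Z)-1-bromoprop-1-en-2-yl]-2-{[(tert-butyldimethylsilyl)oxy]methyl}-2-(triethylsilyloxy)cyclopentyl]-3-methylhex-4-enoic acid | CC(C)(C)[Si](C)(C)OC[C@@]1(O[Si](CC)(CC)CC)C[C@@H](/C(C)=C\Br)C[C@H]1[C@H]([C@H](C)/C=C/C)C(=O)O | intermediate
26 | (2S,3R,4E)-2-[(1S,2R,4S)-4-[(Z)-1-bromoprop-1-en-2-yl]-2-hydroxy-2-(hydroxymethyl)cyclopentyl]-3-methylhex-4-enoic acid | OC[C@@]1(O)C[C@@H](/C(C)=C\Br)C[C@H]1[C@H]([C@H](C)/C=C/C)C(=O)O | intermediate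
27 | (4S,4aS,6S,7aR)-6-[(Z)-1-bromoprop-1-en-2-yl]-7a-hydroxy-4-[(2R,3E)-pent-3-en-2-yl]hexahydrocyclopenta[c]pyran-3(1H)-one | O2C[C@@]1(O)C[C@@H](/C(C)=C\Br)C[C@H]1[C@H]([C@H](C)/C=C/C)C2=O | intermediate
28 | (4S,5R,6E)-4-[(1S,2R,4S)-4-[(Z)-1-bromoprop-1-en-2-yl]-2-hydroxy-2-(hydroxymethyl)cyclopentyl]-5-methylocta-1,6-dien-3-one (open form) | OC[C@@]1(O)C[C@@H](/C(C)=C\Br)C[C@H]1[C@H]([C@H](C)/C=C/C)C(=O)C=C | intermediate
29 | (4R,5S)-5-[(1S,2R,4S)-4-[(Z)-1-bromoprop-1-en-2-yl]-2-hydroxy-2-(hydroxymethyl)cyclopentyl]-4-methylcyclopent-2-en-1-one | OC[C@@]1(O)C[C@@H](/C(C)=C\Br)C[C@H]1[C@H]1C(=O)C=C[C@H]1C | intermediate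
30 | {(1R,2S,4S)-4-[(Z)-1-bromoprop-1-en-2-yl]-1-hydroxy-2-[(1S,5R)-5-methyl-2-oxocyclopent-3-en-1-yl]cyclopentyl}methyl acetate | CC(=O)OC[C@@]1(O)C[C@@H](/C(C)=C\Br)C[C@H]1[C@H]1C(=O)C=C[C@H]1C | intermediate
31 | 2-methylbut-3-yn-2-ol | C#CC(C)(C)O | starting material
32 | 2-hydroperoxy-2-methylbut-3-yne | C#CC(C)(C)OO | intermediate
33 | 2-methoxy-2-[(2-methylbut-3-yn-2-yl)peroxy]propane | C#CC(C)(C)OOC(C)(C)OC | intermediate
34 | tributyl{(E)-3-[(2-methoxypropan-2-yl)peroxy]-3-methylbut-1-en-1-yl}stannane | CCCC[Sn](CCCC)(CCCC)/C=C/C(C)(C)OOC(C)(C)OC | intermediate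
35 | {(1R,2S,4S)-1-hydroxy-4-[(2Z,4E)-6-[(2-methoxypropan-2-yl)peroxy]-6-methylhepta-2,4-dien-2-yl]-2-[(1S,5R)-5-methyl-2-oxocyclopent-3-en-1-yl]cyclopentyl}methyl acetate | CC(=O)OC[C@@]1(O)C[C@@H](/C(C)=C\C=C\C(C)(C)OOC(C)(C)OC)C[C@H]1[C@H]1C(=O)C=C[C@H]1C | intermediate
36 | [(1R,2S,4S)-1-hydroxy-4-[(2Z,4E)-6-hydroperoxy-6-methylhepta-2,4-dien-2-yl]-2-[(1S,5R)-5-methyl-2-oxocyclopent-3-en-1-yl]cyclopentyl]methyl acetate | CC(=O)OC[C@@]1(O)C[C@@H](/C(C)=C\C=C\C(C)(C)OO)C[C@H]1[C@H]1C(=O)C=C[C@H]1C | target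

Total step count: 20.
Longest linear sequence: 15 steps (steps 2 to 8, 10 to 15, 19 and 20, from 5).

The three steps most likely to fail

Step 3 (key step). The cycloaddition may stop at an open-chain Mukaiyama–Michael stage, the Lewis acid may cleave the silyl dienol ether, and endo or facial control may erode if the chelate is not maintained. The fallback drops the Lewis acid and replaces asymmetric induction by resolution on the auxiliary. Setting out from 7, a thermal Diels–Alder reaction with acryloyl chloride (CH2Cl2, −40 → 0 °C, 2,6-di-tert-butylpyridine) should give the racemic endo acid chloride F1. Acylation of the lithium salt of 1 (n-BuLi, THF, −78 °C) with F1 gives 8 together with its diastereomer F2, which is removed by chromatography. The route is rejoined at 8.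

Step 2. The sigmatropic equilibration may stay incomplete or run on to other diene regioisomers, and the diene may dimerise on heating. The fallback generates the extended dienolate regiospecifically by reduction. Setting out from 5, radical bromination at the ring γ-carbon (N-bromosuccinimide, dibenzoyl peroxide (cat.), PhCF3, 80 °C) gives racemic 4-bromo-3-methylcyclopent-2-en-1-one F3. Zinc insertion in the presence of Et3SiCl (Zn, MeCN/Et2O, 0 °C) forms the zinc dienolate and traps it on oxygen at low temperature, which gives 7 without passing through 6. The route is rejoined at 7.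

Step 19. Oxidative addition into the hindered (Z)-bromide may be slow, the alkene geometry may be lost, and low-valent palladium may reduce the peroxide. The fallback is a Heck alkenylation in place of transmetalation. Commercial 2-methylbut-3-en-2-ol is converted by the operations of steps 16 and 17 into the hydroperoxide F4 and its peroxyketal F5. Setting out from 30, coupling with F5 (Pd(OAc)2, Ag2CO3, DMF, 45 °C) proceeds by syn-carbopalladation of the terminal alkene and the only possible β-hydride elimination, which should give the (E)-alkene, that is 35. The route is rejoined at 35.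

Further compounds
F1 | step 3 | 5-methyl-1-(triethylsilyloxy)bicyclo[2.2.1]hept-5-ene-2-endo-carbonyl chloride (racemic; one enantiomer drawn) | C2[C@@]1(O[Si](CC)(CC)CC)C[C@@H](C(C)=2)C[C@H]1C(Cl)=O
F2 | step 3 | (4S)-4-benzyl-3-{[(1R,2S,4R)-5-methyl-1-(triethylsilyloxy)bicyclo[2.2.1]hept-5-en-2-yl]carbonyl}-1,3-oxazolidin-2-one (diastereomer of 8) | C2[C@]1(O[Si](CC)(CC)CC)C[C@H](C(C)=2)C[C@@H]1C(=O)N3[C@@H](Cc4ccccc4)COC3=O
F3 | step 2 | 4-bromo-3-methylcyclopent-2-en-1-one (racemic) | CC1=CC(=O)CC1Br
F4 | step 19 | 2-hydroperoxy-2-methylbut-3-ene | C=CC(C)(C)OO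
F5 | step 19 | 2-methoxy-2-[(2-methylbut-3-en-2-yl)peroxy]propane | C=CC(C)(C)OOC(C)(C)OC
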